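**Plan**
- Retrosynthetic cuts: the four O–benzyl bonds; the C11–aryl bond of the side chain to ring B; the ester O–C4 bond; in ring A the C6–undecyl and C1–carboxyl bonds, cut together; the C5–C6 bond of the carbinol chain.
- Enabling feature: in ring A the carboxyl carbon C1 lies between the C2 oxygen and the C6 undecyl group. C1 and C6 therefore map onto the two carbons of a 3,5-dioxygenated benzyne, and the flanking C2 oxygen decides which end takes the nucleophile and which the electrophile.
- Forward order: the ring A acid is built by iodination, triflation and a three-component aryne coupling (alkyl Grignard, then CO2). (S)-Undec-10-en-4-ol is made from the epoxide and joined to the acid as its ester. Ring B is then attached by hydroboration and B-alkyl Suzuki–Miyaura coupling, and the benzyl ethers are removed. Both arenes are bought and no ring is formed.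
- Stereochemistry: the single stereocentre comes from (S)-2-propyloxirane, is untouched in the epoxide opening, and is inverted once, in the Mitsunobu esterification, to the (R) configuration of the target.

Key step: step 4

Assumption: 3,5-bis(benzyloxy)phenol, 1-bromo-3,5-bis(benzyloxy)benzene and (S)-2-propyloxirane are treated as purchased materials; all four phenols are carried as benzyl ethers, which tolerate Grignard reagents and are removed together at the end.

**Step 1**
Reactants: 1 3,5-bis(benzyloxy)phenol
Product: 2 3,5-bis(benzyloxy)-2-iodophenol
Conditions: NIS (1.0 equiv), CH2Cl2, −78 → 0 °C, dark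
Reagents that add atoms: N-iodosuccinimide, O=C1CCC(=O)N1I
Why: Electrophilic aromatic iodination of the activated phenol should occur at C2, ortho to the hydroxyl and para to a benzyloxy group, because the only other kind of free position is crowded between two benzyloxy groups and N-halosuccinimide halogenation of 3,5-dialkoxyphenols is an established ortho-selective reaction.

**Step 2**
Reactants: 2 3,5-bis(benzyloxy)-2-iodophenol
Product: 3 3,5-bis(benzyloxy)-2-iodophenyl trifluoromethanesulfonate
Conditions: Tf2O (1.2 equiv), pyridine (2 equiv), CH2Cl2, 0 °C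
Reagents that add atoms: trifluoromethanesulfonic anhydride, O=S(=O)(OS(=O)(=O)C(F)(F)F)C(F)(F)F
Why: O-Sulfonylation of a phenol with triflic anhydride and pyridine is routine and converts the hydroxyl into the leaving group needed next to the iodine for aryne formation.

**Step 3**
Reactants: 4 1-bromoundecane
Product: 5 undecylmagnesium bromide (titrated THF solution)
Conditions: Mg turnings (1.3 equiv), I2 (cat.), THF, rt → 45 °C
Reagents that add atoms: magnesium, [Mg]
Why: Grignard formation by insertion of magnesium into a primary alkyl bromide is reliable in THF, and titration fixes the excess used in the aryne step.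

**Step 4**
Reactants: 3 3,5-bis(benzyloxy)-2-iodophenyl trifluoromethanesulfonate; 5 undecylmagnesium bromide
Product: 9 2,4-bis(benzyloxy)-6-undecylbenzoic acid, via magnesiated aryl triflate 6 (not isolated), via 3,5-bis(benzyloxy)benzyne 7 (not isolated), via aryl Grignard adduct 8 (not isolated)
Conditions: 3 in THF added slowly to 5 (3.0 equiv), THF, −78 → 0 °C; CO2 (dry gas), −20 °C → rt; 1 M HCl
Reagents that add atoms: carbon dioxide, O=C=O
Why: Iodine–magnesium exchange between 5 and the C–I bond of 3, which is activated by the two flanking oxygen substituents, should give 6, and loss of magnesium bromide triflate from the two adjacent carbons then gives aryne 7. A second equivalent of 5 should deliver its alkyl group to the aryne carbon remote from the flanking benzyloxy group, because the inductively withdrawing oxygen distorts the aryne so that this terminus is the more electrophilic one and the new carbon–magnesium bond ends up beside oxygen, where it is stabilised inductively and by chelation; the second benzyloxy group is too distant to override this. The hindered aryl Grignard 8 is then carboxylated by CO2, which places the carboxyl between the benzyloxy and undecyl groups exactly as in ring A. The closest known reaction types are aryne generation from ortho-iodoaryl triflates by halogen–magnesium exchange and the addition of alkyl organometallics to 3-alkoxybenzynes followed by carboxylation, the classical entry to 6-alkyl-2-alkoxybenzoic acids. No ring is closed and no stereocentre is formed, so the step needs only regioselective addition, secured by the flanking benzyloxy group, and alkyl rather than aryl addition to the aryne, secured by running 3 into an excess of 5 so that 6 and 8 stay dilute.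

**Step 5**
Reactants: 10 6-bromohex-1-ene; 11 (S)-2-propyloxirane
Product: 13 (S)-undec-10-en-4-ol, via hex-5-enylmagnesium bromide 12 (not isolated)
Conditions: 10 (1.5 equiv), Mg, THF, rt; then 11, CuI (10 mol %), THF, −30 → 0 °C; aq NH4Cl
Reagents that add atoms: none
Why: Copper-catalysed opening of a terminal epoxide by a primary Grignard reagent proceeds by SN2 attack at the unsubstituted carbon, so the carbinol centre of 11 is not touched and 13 keeps the (S) configuration, while any cyclopentylmethyl by-product from radical cyclisation during Grignard formation lacks an alkene and is left behind at step 7.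

**Step 6**
Reactants: 9 2,4-bis(benzyloxy)-6-undecylbenzoic acid; 13 (S)-undec-10-en-4-ol
Product: 14 (R)-undec-10-en-4-yl 2,4-bis(benzyloxy)-6-undecylbenzoate
Conditions: PPh3 (1.5 equiv), DIAD (1.5 equiv), toluene, 0 °C → rt
Reagents that add atoms: none
Why: In the Mitsunobu esterification the acidic, di-ortho-substituted benzoate attacks the alkoxyphosphonium ion of 13 in an SN2 displacement, which avoids attack at the crowded carbonyl and inverts C4 from (S) to the (R) configuration of the target.

**Step 7**
Reactants: 14 (R)-undec-10-en-4-yl 2,4-bis(benzyloxy)-6-undecylbenzoate; 15 1-bromo-3,5-bis(benzyloxy)benzene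
Product: 17 (R)-11-[3,5-bis(benzyloxy)phenyl]undecan-4-yl 2,4-bis(benzyloxy)-6-undecylbenzoate, via B-alkyl-9-BBN adduct 16 (not isolated)
Conditions: 9-BBN (1.5 equiv), THF, 0 °C → rt; then 15 (1.3 equiv), Pd(dppf)Cl2 (5 mol %), K3PO4 (3 M aq, 3 equiv), DMF, 60 °C
Reagents that add atoms: none
Why: Anti-Markovnikov hydroboration of the terminal alkene with 9-BBN followed by B-alkyl Suzuki–Miyaura coupling (oxidative addition of 15 to zerovalent palladium, base-assisted transmetalation, reductive elimination) should form the C11–aryl bond, the hindered benzoate being inert to the borane and to aqueous phosphate and the stereocentre not being involved.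

**Step 8**
Reactants: 17 (R)-11-[3,5-bis(benzyloxy)phenyl]undecan-4-yl 2,4-bis(benzyloxy)-6-undecylbenzoate
Product: 18 (R)-11-(3,5-dihydroxyphenyl)undecan-4-yl 2,4-dihydroxy-6-undecylbenzoate (CNP0146287.1)
Conditions: H2 (1 atm), 10% Pd/C, EtOAc–MeOH, rt
Reagents that add atoms: none
Why: Catalytic hydrogenolysis should cleave the four benzyl aryl ethers under neutral conditions that leave the secondary alkyl benzoate and its stereocentre untouched, releasing the four phenols of the target.

**Compound list**
1 | 3,5-bis(benzyloxy)phenol | Oc1cc(OCc2ccccc2)cc(OCc2ccccc2)c1 | starting material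
2 | 3,5-bis(benzyloxy)-2-iodophenol | Oc1cc(OCc2ccccc2)cc(OCc2ccccc2)c1I | intermediate
3 | 3,5-bis(benzyloxy)-2-iodophenyl trifluoromethanesulfonate | FC(F)(F)S(=O)(=O)Oc1cc(OCc2ccccc2)cc(OCc2ccccc2)c1I | intermediate
4 | 1-bromoundecane | CCCCCCCCCCCBr | starting material
5 | undecylmagnesium bromide | CCCCCCCCCCC[Mg]Br | intermediate
6 | 2,4-bis(benzyloxy)-6-(trifluoromethanesulfonyloxy)phenylmagnesium bromide (magnesiated aryl triflate) | FC(F)(F)S(=O)(=O)Oc1cc(OCc2ccccc2)cc(OCc2ccccc2)c1[Mg]Br | intermediate
7 | 3,5-bis(benzyloxy)benzyne | C1#CC(OCc2ccccc2)=CC(OCc2ccccc2)=C1 | intermediate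
8 | 2,4-bis(benzyloxy)-6-undecylphenylmagnesium bromide (aryl Grignard adduct) | CCCCCCCCCCCc1cc(OCc2ccccc2)cc(OCc2ccccc2)c1[Mg]Br | intermediate
9 | 2,4-bis(benzyloxy)-6-undecylbenzoic acid | CCCCCCCCCCCc1cc(OCc2ccccc2)cc(OCc2ccccc2)c1C(=O)O | intermediate
10 | 6-bromohex-1-ene | C=CCCCCBr | starting material
11 | (S)-2-propyloxirane | CCC[C@H]1CO1 | starting material
12 | hex-5-enylmagnesium bromide | C=CCCCC[Mg]Br | intermediate
13 | (S)-undec-10-en-4-ol | CCC[C@H](O)CCCCCC=C | intermediate
14 | (R)-undec-10-en-4-yl 2,4-bis(benzyloxy)-6-undecylbenzoate | CCCCCCCCCCCc1cc(OCc2ccccc2)cc(OCc2ccccc2)c1C(=O)O[C@H](CCC)CCCCCC=C | intermediate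
15 | 1-bromo-3,5-bis(benzyloxy)benzene | Brc1cc(OCc2ccccc2)cc(OCc2ccccc2)c1 | starting material
16 | (R)-11-(9-borabicyclo[3.3.1]nonan-9-yl)undecan-4-yl 2,4-bis(benzyloxy)-6-undecylbenzoate (B-alkyl-9-BBN adduct) | CCCCCCCCCCCc1cc(OCc2ccccc2)cc(OCc2ccccc2)c1C(=O)O[C@H](CCC)CCCCCCCB1C2CCCC1CCC2 | intermediate
17 | (R)-11-[3,5-bis(benzyloxy)phenyl]undecan-4-yl 2,4-bis(benzyloxy)-6-undecylbenzoate | CCCCCCCCCCCc1cc(OCc2ccccc2)cc(OCc2ccccc2)c1C(=O)O[C@H](CCC)CCCCCCCc1cc(OCc2ccccc2)cc(OCc2ccccc2)c1 | intermediate
18 | (R)-11-(3,5-dihydroxyphenyl)undecan-4-yl 2,4-dihydroxy-6-undecylbenzoate | CCCCCCCCCCCc1cc(O)cc(O)c1C(=O)O[C@H](CCC)CCCCCCCc1cc(O)cc(O)c1 | target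

**Step count**
Total: 8 steps. Longest linear sequence: 6 steps (steps 1, 2, 4, 6, 7, 8, from 3,5-bis(benzyloxy)phenol).

**Steps most likely to fail**

Step 4. The aryne may be consumed by hydride transfer from the β-hydrogens of the alkyl Grignard or by attack of the aryl magnesium species, or the alkyl group may add with incomplete regiocontrol; in addition, the acid has to be separated from dodecanoic acid formed from surplus Grignard reagent. The fallback avoids the aryne and sets out from 15 and 5. Kumada–Corriu coupling (Pd(dppf)Cl2 cat., THF, reflux) should give 1,3-bis(benzyloxy)-5-undecylbenzene F1. Vilsmeier–Haack formylation (POCl3, DMF, 0 → 70 °C), which on 5-alkylresorcinol diethers goes beside the alkyl chain and para to an ether oxygen, should give 2,4-bis(benzyloxy)-6-undecylbenzaldehyde F2. Pinnick oxidation (NaClO2, NaH2PO4, 2-methylbut-2-ene, t-BuOH–H2O) then returns to the route at 9.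

Step 1. Iodination may also take place para to the hydroxyl, or twice, giving material that cannot form the required aryne. The fallback sets out from 1. Bromination with NBS (CH2Cl2, −78 °C), whose ortho selectivity on this type of phenol is established, should give 3,5-bis(benzyloxy)-2-bromophenol F3. Treatment with n-BuLi (2.2 equiv, THF, −78 °C), which first forms the lithium phenoxide and then exchanges bromine for lithium, followed by I2, returns to the route at 2.

Step 6. The activated secondary alcohol may eliminate to an alkene, or the hindered carboxylate may react too slowly, so that conversion or inversion is incomplete. The fallback sets out from 13. Mesylation (MsCl, Et3N, CH2Cl2, 0 °C) should give (S)-undec-10-en-4-yl methanesulfonate F4, a preformed electrophile. SN2 displacement by the cesium salt of 9 (Cs2CO3, DMF, 50 °C) inverts the centre and returns to the route at 14.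

**Further compounds**
F1 | step 4 | 1,3-bis(benzyloxy)-5-undecylbenzene | CCCCCCCCCCCc1cc(OCc2ccccc2)cc(OCc2ccccc2)c1
F2 | step 4 | 2,4-bis(benzyloxy)-6-undecylbenzaldehyde | CCCCCCCCCCCc1cc(OCc2ccccc2)cc(OCc2ccccc2)c1C=O
F3 | step 1 | 3,5-bis(benzyloxy)-2-bromophenol | Oc1cc(OCc2ccccc2)cc(OCc2ccccc2)c1Br
F4 | step 6 | (S)-undec-10-en-4-yl methanesulfonate | CCC[C@H](OS(C)(=O)=O)CCCCCC=C
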